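## Retrosynthetic overview

1. Ring B is closed last: the diene C–C bond (exocyclic-methylene carbon to ring-C alkene carbon) comes from an intramolecular Ni-catalysed reductive coupling of a 2-iodoalkene with an enol triflate.
2. The enol triflate and the side-chain CH(CH3) centre come from one Me2CuLi addition/triflation of an (E)-alkylidene ketone, made by aldol condensation of CD dione 12 with A-ring aldehyde 7.
3. Ring C (trans-hydrindane) comes from a photochemical 1,5-acyl shift of a cyclopropyl enol lactone built from thujone (ring D, bought) and tert-butyl acrylate.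
4. Ring A comes from (S)-citronellal: α-methylenation, RCM, anti conjugate addition of a silylvinyl copper reagent, C1 equilibration, two-carbon homologation.
5. Order of ring formation: A (RCM), D (bought), C (photochemical), B (Ni).

Assumption: commercial thujone (α/β mixture, both 1S,5R; drawn as (−)-α-thujone) is used, because C4 becomes a planar enolate in step 6. Small reagents appear on the reagent lines and are not numbered. Ring-CD locants (C1–C7a) are those of the indene names.

## Route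

Step 1
Reactants: 1 (S)-citronellal [(3S)-3,7-dimethyloct-6-enal]
Product: 2 (3S)-3,7-dimethyl-2-methylideneoct-6-enal
Conditions: 37% aq. HCHO, pyrrolidine (10 mol%), EtCO2H (10 mol%), i-PrOH, 45 °C
Reagents that add atoms: formaldehyde, C=O
Why: Amine-catalysed Mannich-type α-methylenation (aldol condensation with formaldehyde) is general for α-CH2 aldehydes and leaves the C3 stereocentre untouched.

Step 2
Reactants: 2 (3S)-3,7-dimethyl-2-methylideneoct-6-enal
Product: 3 (5S)-5-methylcyclopent-1-ene-1-carbaldehyde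
Conditions: Hoveyda–Grubbs II (3 mol%), CH2Cl2 (0.05 M), 40 °C
Reagents that add atoms: none
Why: Ring-closing metathesis between the acrolein-type alkene and the prenyl alkene gives the five-membered enal, driven by loss of volatile isobutene, with the stereocentre unchanged.

Step 3
Reactants: 3 (5S)-5-methylcyclopent-1-ene-1-carbaldehyde
Product: 5 (1S,2S,5S)-2-methyl-5-[1-(trimethylsilyl)ethenyl]cyclopentane-1-carbaldehyde, via silyl enol ether 4 (not isolated)
Conditions: CH2=C(SiMe3)MgBr (1.5 equiv), CuBr·SMe2 (10 mol%), TMSCl, THF, −78 °C; 1 M HCl; DBU (0.2 equiv), CH2Cl2, rt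
Reagents that add atoms: [1-(trimethylsilyl)ethenyl]magnesium bromide, C=C([Mg]Br)[Si](C)(C)C
Why: Cu-catalysed, TMSCl-accelerated conjugate addition of the Grignard reagent places the silylvinyl group on the β-carbon anti to the pseudoaxial ring methyl (2,5-trans), and DBU then equilibrates the aldehyde-bearing carbon to the isomer trans to the bulky silylvinyl group and hence cis to methyl.

Step 4
Reactants: 5 (1S,2S,5S)-2-methyl-5-[1-(trimethylsilyl)ethenyl]cyclopentane-1-carbaldehyde
Product: 6 trimethyl{1-[(1S,2S,3S)-2-ethenyl-3-methylcyclopentyl]ethenyl}silane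
Conditions: Ph3PCH3Br, KOt-Bu, THF, 0 °C
Reagents that add atoms: methyltriphenylphosphonium bromide, C[P+](c1ccccc1)(c1ccccc1)c1ccccc1.[Br-]
Why: Wittig methylenation of an α-branched aldehyde is reliable, and because the aldehyde is already the thermodynamic epimer the basic ylide cannot erode it.

Step 5
Reactants: 6 trimethyl{1-[(1S,2S,3S)-2-ethenyl-3-methylcyclopentyl]ethenyl}silane
Product: 7 3-{(1S,2S,5S)-2-methyl-5-[1-(trimethylsilyl)ethenyl]cyclopentyl}propanal
Conditions: Rh(acac)(CO)2 (1 mol%), Xantphos (2 mol%), CO/H2 (1:1, 10 bar), toluene, 80 °C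
Reagents that add atoms: carbon monoxide, [C-]#[O+]
Why: Linear-selective Rh/Xantphos hydroformylation converts only the monosubstituted vinyl group, the hindered 1,1-disubstituted vinylsilane being inert, and forms no stereocentre.

Step 6
Reactants: 8 (−)-α-thujone [(1S,4R,5R)-4-methyl-1-(propan-2-yl)bicyclo[3.1.0]hexan-3-one]
Product: 9 tert-butyl 3-[(1S,4R,5S)-4-methyl-3-oxo-1-(propan-2-yl)bicyclo[3.1.0]hexan-4-yl]propanoate
Conditions: tert-butyl acrylate (1.2 equiv), KOt-Bu (0.2 equiv), t-BuOH–THF, 0 °C → rt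
Reagents that add atoms: tert-butyl acrylate, C=CC(=O)OC(C)(C)C
Why: Base-catalysed Michael addition under equilibrating conditions goes through the more substituted C3–C4 enolate (C2 is neopentyl-like, as in the known annulations of thujone), and the acceptor enters anti to the cyclopropane CH2, so the quaternary C4 carries the side chain anti and the methyl syn to C6.

Step 7
Reactants: 9 tert-butyl 3-[(1S,4R,5S)-4-methyl-3-oxo-1-(propan-2-yl)bicyclo[3.1.0]hexan-4-yl]propanoate
Product: 11 enol δ-lactone of keto acid 10 (3,4-dihydro-2H-pyran-2-one fused across C3–C4 of the thujane ring with the enol double bond C2=C3), via keto acid 10 (not isolated)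
Conditions: TFA, CH2Cl2, 0 °C; evaporate; Ac2O, NaOAc, 110 °C
Reagents that add atoms: none
Why: tert-Butyl ester acidolysis followed by classical dehydrative enol-lactonisation of a δ-keto acid, which can only enolise toward C2 because C4 is quaternary, changes no stereocentre.

Step 8
Reactants: 11 enol δ-lactone
Product: 12 (3aS,7aR)-7a-methyl-3-(propan-2-yl)-3a,4,7,7a-tetrahydro-1H-indene-1,5(6H)-dione
Conditions: hν (254 nm, quartz flow reactor), degassed MeCN (5 mM), 20 °C, recycle of unreacted 11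
Reagents that add atoms: none
Why: Proposed new method: a photochemical 1,5-acyl shift (interrupted photo-Fries) in which excitation homolyses the enol-ester O–acyl bond as in the known 1,3-acyl shift of enol esters and enol lactones (the closest known reaction type, together with Norrish type I recombination), the enoxyl radical has its spin on C2 next to the cyclopropane so that cyclopropylcarbinyl opening of the external C1–C6 bond (thujone radical-clock behaviour, about 10^7–10^8 s−1) moves the radical to the CH2 group, and recombination of the tethered acyl/alkyl 1,6-biradical closes the cyclohexanone; the ring-fusion CH is never touched and the tether lies on the opposite face, so the fusion is trans, and any normal 1,3-shift product (a cyclopropyl β-diketone) re-enters the same biradical by Norrish I cleavage.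

Step 9
Reactants: 12 (3aS,7aR)-7a-methyl-3-(propan-2-yl)-3a,4,7,7a-tetrahydro-1H-indene-1,5(6H)-dione; 7 3-{(1S,2S,5S)-2-methyl-5-[1-(trimethylsilyl)ethenyl]cyclopentyl}propanal
Product: 16 (3aS,6E,7aR)-7a-methyl-6-{3-[(1S,2S,5S)-2-methyl-5-[1-(trimethylsilyl)ethenyl]cyclopentyl]propylidene}-3-(propan-2-yl)-3a,4,7,7a-tetrahydro-1H-indene-1,5(6H)-dione, via lithium enolate 13 (not isolated), via lithium aldolate 14 (not isolated), via mesylate 15 (not isolated)
Conditions: LDA, THF, −78 °C; 7; MsCl, −78 → 0 °C; DBU, rt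
Reagents that add atoms: none
Why: Crossed aldol condensation in which kinetic deprotonation of the trans-fused 5-ketone occurs at C6 (as at C2 of 3-keto-5α-steroids; the cyclopentenone has no α-hydrogen) and E1cB elimination of the mesylate gives the thermodynamically preferred (E)-alkylidene ketone with no lasting new stereocentre.

Step 10
Reactants: 16 (E)-alkylidene dione
Product: 18 (3aS,7aR)-7a-methyl-6-{(2S)-4-[(1S,2S,5S)-2-methyl-5-[1-(trimethylsilyl)ethenyl]cyclopentyl]butan-2-yl}-1-oxo-3-(propan-2-yl)-3a,4,7,7a-tetrahydro-1H-inden-5-yl trifluoromethanesulfonate, via lithium enolate 17 (not isolated)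
Conditions: Me2CuLi (1.15 equiv; from MeLi, CuI), Et2O–THF, −78 °C; PhNTf2, −78 → 0 °C
Reagents that add atoms: lithium dimethylcuprate, [Li+].C[Cu-]C; N-phenylbis(trifluoromethanesulfonimide), O=S(=O)(N(c1ccccc1)S(=O)(=O)C(F)(F)F)C(F)(F)F
Why: Gilman cuprate 1,4-addition to the s-cis exocyclic enone with regiospecific O-triflation of the enolate, in which methyl attacks the exocyclic β-carbon from the equatorial face away from the axial angular methyl (1,3 to C6), which with the (E)-alkylidene gives the (S)-methine, while the β,β-disubstituted cyclopentenone reacts far more slowly.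

Step 11
Reactants: 18 enol triflate enone
Product: 19 (1R,3aS,7aR)-1-hydroxy-7a-methyl-6-{(2S)-4-[(1S,2S,5S)-2-methyl-5-[1-(trimethylsilyl)ethenyl]cyclopentyl]butan-2-yl}-3-(propan-2-yl)-3a,4,7,7a-tetrahydro-1H-inden-5-yl trifluoromethanesulfonate
Conditions: NaBH4, CeCl3·7H2O, MeOH, −40 °C
Reagents that add atoms: none
Why: Luche 1,2-reduction in which hydride attacks C1 anti to the adjacent angular methyl (as in 17-ketosteroid reductions), giving the alcohol cis to that methyl.

Step 12
Reactants: 19 allylic alcohol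
Product: 20 (1R,3S,3aS,7aR)-1-hydroxy-7a-methyl-6-{(2S)-4-[(1S,2S,5S)-2-methyl-5-[1-(trimethylsilyl)ethenyl]cyclopentyl]butan-2-yl}-3-(propan-2-yl)-2,3,3a,4,7,7a-hexahydro-1H-inden-5-yl trifluoromethanesulfonate
Conditions: H2 (1 atm), [Ir(cod)(PCy3)(py)]PF6 (2 mol%), CH2Cl2, 0 °C, short reaction time
Reagents that add atoms: none
Why: Hydroxyl-directed (Crabtree) hydrogenation delivers H2 to the cyclopentene from the face of the C1–OH, which puts the isopropyl group trans to OH and angular methyl, while the tetrasubstituted enol triflate and the hindered non-coordinating vinylsilane react much more slowly.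

Step 13
Reactants: 20 saturated alcohol
Product: 21 (1R,3S,3aS,7aR)-1-hydroxy-6-{(2S)-4-[(1S,2S,5S)-2-(1-iodoethenyl)-5-methylcyclopentyl]butan-2-yl}-7a-methyl-3-(propan-2-yl)-2,3,3a,4,7,7a-hexahydro-1H-inden-5-yl trifluoromethanesulfonate
Conditions: NIS, MeCN–ClCH2CN (4:1), 0 °C
Reagents that add atoms: N-iodosuccinimide, O=C1CCC(=O)N1I
Why: ipso-Iododesilylation of the 1,1-disubstituted vinylsilane gives the 2-iodoalkene, the electron-poor enol triflate being inert, and touches no stereocentre.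

Step 14
Reactants: 21 iodoalkene enol triflate
Product: 22 CNP0544018.1 (target)
Conditions: NiBr2·glyme (20 mol%), dtbbpy (24 mol%), Zn, NaI, DMA (2 mM, slow addition), 40 °C
Reagents that add atoms: none
Why: Ni-catalysed reductive alkenyl–alkenyl cross-electrophile coupling (alkenyl iodide with alkenyl triflate, Zn as reductant), run intramolecularly, closes the eight-membered ring and forms the 1,3-diene directly while tolerating the free hydroxyl and involving no stereocentre.

## Compound list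

1 | (S)-citronellal, (3S)-3,7-dimethyloct-6-enal | C[C@@H](CCC=C(C)C)CC=O | starting material
2 | (3S)-3,7-dimethyl-2-methylideneoct-6-enal | C[C@@H](CCC=C(C)C)C(=C)C=O | intermediate
3 | (5S)-5-methylcyclopent-1-ene-1-carbaldehyde | C[C@H]1CCC=C1C=O | intermediate
4 | trimethyl({(2S,5S)-2-methyl-5-[1-(trimethylsilyl)ethenyl]cyclopentylidene}methoxy)silane | C[Si](C)(C)OC=C1[C@@H](C(=C)[Si](C)(C)C)CC[C@@H]1C | intermediate (not isolated)
5 | (1S,2S,5S)-2-methyl-5-[1-(trimethylsilyl)ethenyl]cyclopentane-1-carbaldehyde | O=C[C@@H]1[C@@H](C(=C)[Si](C)(C)C)CC[C@@H]1C | intermediate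
6 | trimethyl{1-[(1S,2S,3S)-2-ethenyl-3-methylcyclopentyl]ethenyl}silane | C=C[C@@H]1[C@@H](C(=C)[Si](C)(C)C)CC[C@@H]1C | intermediate
7 | 3-{(1S,2S,5S)-2-methyl-5-[1-(trimethylsilyl)ethenyl]cyclopentyl}propanal | O=CCC[C@@H]1[C@@H](C(=C)[Si](C)(C)C)CC[C@@H]1C | intermediate
8 | (−)-α-thujone, (1S,4R,5R)-4-methyl-1-(propan-2-yl)bicyclo[3.1.0]hexan-3-one | C[C@@H]1[C@H]2C[C@]2(CC1=O)C(C)C | starting material
9 | tert-butyl 3-[(1S,4R,5S)-4-methyl-3-oxo-1-(propan-2-yl)bicyclo[3.1.0]hexan-4-yl]propanoate | CC(C)(C)OC(=O)CC[C@@]1(C)C(=O)C[C@@]2(C(C)C)[C@@H]1C2 | intermediate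
10 | 3-[(1S,4R,5S)-4-methyl-3-oxo-1-(propan-2-yl)bicyclo[3.1.0]hexan-4-yl]propanoic acid | OC(=O)CC[C@@]1(C)C(=O)C[C@@]2(C(C)C)[C@@H]1C2 | intermediate (not isolated)
11 | enol δ-lactone of 10 (lactone O on C3, enol double bond C2=C3, ring stereocentres as in 9) | O=C1CC[C@@]2(C)C(=C[C@@]3(C(C)C)[C@@H]2C3)O1 | intermediate
12 | (3aS,7aR)-7a-methyl-3-(propan-2-yl)-3a,4,7,7a-tetrahydro-1H-indene-1,5(6H)-dione (trans-fused) | O=C1CC[C@@]2(C)C(=O)C=C(C(C)C)[C@@H]2C1 | intermediate
13 | lithium C5–C6 enolate of 12 | [Li+].[O-]C1=CC[C@@]2(C)C(=O)C=C(C(C)C)[C@@H]2C1 | intermediate (not isolated)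
14 | lithium aldolate from 13 and 7 (C6 and carbinol carbon as mixtures) | [Li+].[O-]C(CC[C@@H]1[C@@H](C(=C)[Si](C)(C)C)CC[C@@H]1C)C1C[C@@]2(C)C(=O)C=C(C(C)C)[C@@H]2CC1=O | intermediate (not isolated)
15 | methanesulfonate of the aldol adduct | CS(=O)(=O)OC(CC[C@@H]1[C@@H](C(=C)[Si](C)(C)C)CC[C@@H]1C)C1C[C@@]2(C)C(=O)C=C(C(C)C)[C@@H]2CC1=O | intermediate (not isolated)
16 | (3aS,6E,7aR)-7a-methyl-6-{3-[(1S,2S,5S)-2-methyl-5-[1-(trimethylsilyl)ethenyl]cyclopentyl]propylidene}-3-(propan-2-yl)-3a,4,7,7a-tetrahydro-1H-indene-1,5(6H)-dione | O=C1/C(=C/CC[C@@H]3[C@@H](C(=C)[Si](C)(C)C)CC[C@@H]3C)C[C@@]2(C)C(=O)C=C(C(C)C)[C@@H]2C1 | intermediate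
17 | lithium C5–C6 enolate after methyl addition (side-chain methine S) | [Li+].[O-]C1=C(C[C@@]2(C)C(=O)C=C(C(C)C)[C@@H]2C1)[C@@H](C)CC[C@@H]3[C@@H](C(=C)[Si](C)(C)C)CC[C@@H]3C | intermediate (not isolated)
18 | (3aS,7aR)-7a-methyl-6-{(2S)-4-[(1S,2S,5S)-2-methyl-5-[1-(trimethylsilyl)ethenyl]cyclopentyl]butan-2-yl}-1-oxo-3-(propan-2-yl)-3a,4,7,7a-tetrahydro-1H-inden-5-yl trifluoromethanesulfonate | FC(F)(F)S(=O)(=O)OC1=C(C[C@@]2(C)C(=O)C=C(C(C)C)[C@@H]2C1)[C@@H](C)CC[C@@H]3[C@@H](C(=C)[Si](C)(C)C)CC[C@@H]3C | intermediate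
19 | (1R,3aS,7aR)-1-hydroxy analogue of 18 (OH cis to the angular methyl) | FC(F)(F)S(=O)(=O)OC1=C(C[C@@]2(C)[C@H](O)C=C(C(C)C)[C@@H]2C1)[C@@H](C)CC[C@@H]3[C@@H](C(=C)[Si](C)(C)C)CC[C@@H]3C | intermediate
20 | (1R,3S,3aS,7aR)-1-hydroxy-7a-methyl-6-{(2S)-4-[(1S,2S,5S)-2-methyl-5-[1-(trimethylsilyl)ethenyl]cyclopentyl]butan-2-yl}-3-(propan-2-yl)-2,3,3a,4,7,7a-hexahydro-1H-inden-5-yl trifluoromethanesulfonate | FC(F)(F)S(=O)(=O)OC1=C(C[C@@]2(C)[C@H](O)C[C@@H](C(C)C)[C@@H]2C1)[C@@H](C)CC[C@@H]3[C@@H](C(=C)[Si](C)(C)C)CC[C@@H]3C | intermediate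
21 | (1R,3S,3aS,7aR)-1-hydroxy-6-{(2S)-4-[(1S,2S,5S)-2-(1-iodoethenyl)-5-methylcyclopentyl]butan-2-yl}-7a-methyl-3-(propan-2-yl)-2,3,3a,4,7,7a-hexahydro-1H-inden-5-yl trifluoromethanesulfonate | FC(F)(F)S(=O)(=O)OC1=C(C[C@@]2(C)[C@H](O)C[C@@H](C(C)C)[C@@H]2C1)[C@@H](C)CC[C@@H]3[C@@H](C(I)=C)CC[C@@H]3C | intermediate
22 | CNP0544018.1 (5-8-6-5 tetracyclic dienol) | C=C1C2=C(C[C@@]3(C)[C@H](O)C[C@@H](C(C)C)[C@@H]3C2)[C@@H](C)CC[C@@H]2[C@@H]1CC[C@@H]2C | target

## Step count and risks

Total steps: 14. Longest linear sequence: 11 (steps 1–5, then 9–14).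

**Step 8 (new photochemical 1,5-acyl shift).** The risks are competing ordinary 1,3-acyl shift, ketene formation by disproportionation of the biradical, and secondary photochemistry of the product enone. The fallback uses known radical and nickel chemistry; it sets out from keto ester 9 and returns at dione 12. Phenyltrimethylammonium tribromide in THF brominates the only enolisable ketone position to give the α-bromo ketone F1. Halogen-atom-transfer isomerisation (catalytic hexabutylditin, sun lamp, benzene, 60 °C) opens the cyclopropylcarbinyl radical and gives the ring-opened primary bromide F2. TFA then gives the acid F3, which 2,2′-dipyridyl disulfide and PPh3 convert into the S-(2-pyridyl) thioester F4. A Ni-catalysed reductive alkyl bromide/thioester ketone synthesis (NiCl2·glyme, dtbbpy, Zn, DMA, high dilution) closes the cyclohexanone to 12.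

**Step 14 (eight-membered ring by reductive alkenyl–alkenyl coupling).** The risks are oligomerisation and protodehalogenation. The fallback sets out from 21 and returns at 22 by a different, redox-neutral Pd mode. Miyaura borylation of the alkenyl iodide (PdCl2(PPh3)2, B2pin2, KOPh, toluene, 50 °C) gives the alkenyl boronate F10. Intramolecular Suzuki–Miyaura coupling with the enol triflate (Pd(PPh3)4, Cs2CO3, THF–H2O, high dilution, 60 °C) then gives 22.

**Step 10 (facial selectivity at the exocyclic carbon).** The risk is a low diastereomer ratio at the side-chain methine. The fallback sets this centre by a sigmatropic rearrangement instead of a conjugate addition; it sets out from dione 12 (and alkene 6) and returns at triflate 18.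
- The saturated ketone is ketalised (HC(OMe)3, TsOH, MeOH) to the dimethyl ketal F5.
- Heating F5 with (E)-but-2-en-1-ol and catalytic propionic acid (xylene, 140 °C) gives the crotyl enol ether F6, which is not isolated.
- F6 undergoes Claisen rearrangement through a chair transition state on the face of C6 away from the angular methyl, giving the (2S)-but-3-en-2-yl ketone F7.
- Cross-metathesis of F7 with alkene 6 (Hoveyda–Grubbs II) gives the disubstituted alkene F8.
- Diimide (TsNHNH2, NaOAc) reduces that alkene to ketone F9.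
- Thermodynamic enol triflation (Tf2O, 2,6-di-tert-butyl-4-methylpyridine) gives 18.

Further compounds
F1 | step 8 | tert-butyl 3-[2-bromo-4-methyl-3-oxo-1-(propan-2-yl)bicyclo[3.1.0]hexan-4-yl]propanoate (ring stereocentres as in 9, C2 epimers) | CC(C)(C)OC(=O)CC[C@@]1(C)C(=O)C(Br)[C@@]2(C(C)C)[C@@H]1C2
F2 | step 8 | tert-butyl 3-[(1R,5S)-5-(bromomethyl)-1-methyl-2-oxo-4-(propan-2-yl)cyclopent-3-en-1-yl]propanoate | CC(C)(C)OC(=O)CC[C@@]1(C)C(=O)C=C(C(C)C)[C@@H]1CBr
F3 | step 8 | 3-[(1R,5S)-5-(bromomethyl)-1-methyl-2-oxo-4-(propan-2-yl)cyclopent-3-en-1-yl]propanoic acid | OC(=O)CC[C@@]1(C)C(=O)C=C(C(C)C)[C@@H]1CBr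
F4 | step 8 | S-pyridin-2-yl 3-[(1R,5S)-5-(bromomethyl)-1-methyl-2-oxo-4-(propan-2-yl)cyclopent-3-en-1-yl]propanethioate | O=C(CC[C@@]1(C)C(=O)C=C(C(C)C)[C@@H]1CBr)Sc1ccccn1
F5 | step 10 | (3aS,7aR)-5,5-dimethoxy-7a-methyl-3-(propan-2-yl)-3a,4,5,6,7,7a-hexahydro-1H-inden-1-one | COC1(OC)CC[C@@]2(C)C(=O)C=C(C(C)C)[C@@H]2C1
F6 | step 10 | (3aS,7aR)-5-{[(2E)-but-2-en-1-yl]oxy}-7a-methyl-3-(propan-2-yl)-3a,4,7,7a-tetrahydro-1H-inden-1-one | C/C=C/COC1=CC[C@@]2(C)C(=O)C=C(C(C)C)[C@@H]2C1
F7 | step 10 | (3aS,7aR)-6-[(2S)-but-3-en-2-yl]-7a-methyl-3-(propan-2-yl)-3a,4,7,7a-tetrahydro-1H-indene-1,5(6H)-dione (C6 epimers) | O=C1C([C@@H](C)C=C)C[C@@]2(C)C(=O)C=C(C(C)C)[C@@H]2C1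
F8 | step 10 | cross-metathesis product of F7 and 6: the (E)-alkene joining the (2S)-methine to the cyclopentyl unit of 7 | O=C1C([C@@H](C)/C=C/[C@@H]3[C@@H](C(=C)[Si](C)(C)C)CC[C@@H]3C)C[C@@]2(C)C(=O)C=C(C(C)C)[C@@H]2C1
F9 | step 10 | (3aS,7aR)-7a-methyl-6-{(2S)-4-[(1S,2S,5S)-2-methyl-5-[1-(trimethylsilyl)ethenyl]cyclopentyl]butan-2-yl}-3-(propan-2-yl)-3a,4,7,7a-tetrahydro-1H-indene-1,5(6H)-dione (C6 epimers) | O=C1C([C@@H](C)CC[C@@H]3[C@@H](C(=C)[Si](C)(C)C)CC[C@@H]3C)C[C@@]2(C)C(=O)C=C(C(C)C)[C@@H]2C1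
F10 | step 14 | pinacol alkenylboronate corresponding to 21 (I replaced by Bpin) | FC(F)(F)S(=O)(=O)OC1=C(C[C@@]2(C)[C@H](O)C[C@@H](C(C)C)[C@@H]2C1)[C@@H](C)CC[C@@H]3[C@@H](C(=C)B4OC(C)(C)C(C)(C)O4)CC[C@@H]3C
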